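**Retrosynthetic overview**
1. Target 8 ⇒ 6: both C–Br bonds are made last by double electrophilic bromination of the catechol.
2. 6 ⇒ 4: hydrolysis and decarboxylation remove an ester whose only job is to acidify the sulfone α-carbon.
3. 4 ⇒ catechol 1 + methyl (methylsulfonyl)acetate 2: the aryl–CH bond is the key C–C bond. Catechol C4 (normally nucleophilic) is made electrophilic by oxidation to o-benzoquinone 3 (an enolonium-type reversal of polarity) and is attacked by the sulfonyl-stabilised carbanion.
4. No ring is formed; the benzene ring of catechol is carried through intact.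

Assumption: the target has no stereocentre (it is achiral), so no enantiocontrol is needed and the SMILES is taken as the complete structure.

**Route**

Step 1
Reactants: 1 catechol (benzene-1,2-diol); 2 methyl 2-(methylsulfonyl)acetate
Product: 4 racemic methyl 2-(3,4-dihydroxyphenyl)-2-(methylsulfonyl)acetate, via o-benzoquinone 3 (not isolated)
Conditions: NaIO4 (1.0 equiv, aqueous, added over 30 min), 2 (3 equiv), NaH2PO4/Na2HPO4 buffer pH 7.5–MeCN (3:1), 0 °C, N2; acidify to pH 3, EtOAc
Reagents that add atoms: none
Why: Proposed new method: NaIO4 turns catechol into o-benzoquinone 3, an enolonium-type (polarity-reversed) form of the normally nucleophilic catechol C4, and the soft, ester-acidified α-sulfonyl carbanion of 2 (pKa near 11–12, partly ionised in the buffer) adds to it in a 1,4-Michael sense followed by tautomerisation back to the catechol, which is the mechanism of the closest known reaction type, the Wanzlick-type oxidative (dehydrogenative) coupling of catechols with 1,3-dicarbonyl C–H acids; only the sulfonyl-ester nucleophile is new, and the benzylic stereocentre it creates is formed racemic and is erased in step 2.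

Step 2
Reactants: 4 racemic methyl 2-(3,4-dihydroxyphenyl)-2-(methylsulfonyl)acetate
Product: 6 4-[(methylsulfonyl)methyl]benzene-1,2-diol, via 2-aryl-2-(methylsulfonyl)acetic acid 5 (not isolated)
Conditions: 6 M aq. HCl–AcOH (1:1), 100 °C, N2, 8 h
Reagents that add atoms: none
Why: Acid-catalysed ester hydrolysis gives the α-aryl-α-sulfonyl acetic acid 5, which loses CO2 at 100 °C through the sulfonyl- and aryl-stabilised carbanion (malonic-type decarboxylation), and acid rather than base is used because the phenoxide of a 4-hydroxybenzyl sulfone would expel methanesulfinate via a quinone methide; the racemic stereocentre becomes a CH2 group.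

Step 3
Reactants: 6 4-[(methylsulfonyl)methyl]benzene-1,2-diol
Product: 8 3,4-dibromo-5-[(methylsulfonyl)methyl]benzene-1,2-diol, via 4-bromo-5-[(methylsulfonyl)methyl]catechol 7 (not isolated)
Conditions: Br2 (2.05 equiv), AcOH, 15–20 °C, dark, 3 h
Reagents that add atoms: bromine, BrBr
Why: Electrophilic aromatic bromination (SEAr) of the activated catechol: the first bromine enters para to the hydroxyl that is meta to the side chain (as in 4-alkylcatechols) to give 7, the second enters the open position ortho to the other hydroxyl, and the last free position, wedged between CH2SO2CH3 and OH and meta to the first bromine, is the least reactive and stays free with two equivalents of Br2; no stereocentre is involved.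

**Compound list**
1 | catechol (benzene-1,2-diol) | Oc1ccccc1O | starting material
2 | methyl 2-(methylsulfonyl)acetate | COC(=O)CS(C)(=O)=O | starting material
3 | o-benzoquinone (cyclohexa-3,5-diene-1,2-dione), formed in the flask | O=C1C=CC=CC1=O | intermediate
4 | methyl 2-(3,4-dihydroxyphenyl)-2-(methylsulfonyl)acetate, racemic | COC(=O)C(c1ccc(O)c(O)c1)S(C)(=O)=O | intermediate
5 | 2-(3,4-dihydroxyphenyl)-2-(methylsulfonyl)acetic acid, racemic, formed in the flask | OC(=O)C(c1ccc(O)c(O)c1)S(C)(=O)=O | intermediate
6 | 4-[(methylsulfonyl)methyl]benzene-1,2-diol | CS(=O)(=O)Cc1ccc(O)c(O)c1 | intermediate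
7 | 4-bromo-5-[(methylsulfonyl)methyl]benzene-1,2-diol, formed in the flask | CS(=O)(=O)Cc1cc(O)c(O)cc1Br | intermediate
8 | 3,4-dibromo-5-[(methylsulfonyl)methyl]benzene-1,2-diol (achiral) | CS(=O)(=O)Cc1cc(O)c(O)c(Br)c1Br | target

**Step count**
Total steps: 3. Longest linear sequence: 3.

**Steps most likely to fail, with fallbacks**

Step 1 is the riskiest. o-Benzoquinone is short-lived, the product catechol can be re-oxidised, and the more acidic adduct 4 can arylate a second time. The fallback sets out from compound 2 and makes the same bond with an aryl–palladium electrophile instead of a quinone. Compound 2 is α-arylated with commercial 4-bromo-1,2-dimethoxybenzene (COc1ccc(Br)cc1OC) using Pd(OAc)2, P(t-Bu)3·HBF4 and NaH in dioxane at 80 °C. This gives methyl 2-(3,4-dimethoxyphenyl)-2-(methylsulfonyl)acetate F1. BBr3 in CH2Cl2 (−78 to 0 °C) then removes both aryl O-methyl groups, and the route is rejoined at compound 4.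

Step 3 is next. The second bromine could enter the position between the side chain and the hydroxyl, or a third bromine could follow. The fallback sets out from compound 2 and carries one bromine from the start, so that only a para-to-hydroxyl bromination remains.
- Commercial 3-bromocatechol (Oc1cccc(Br)c1O) is oxidised under the step 1 conditions to 3-bromo-o-benzoquinone F2, which 2 attacks at C5, remote from the bromine, to give methyl 2-(3-bromo-4,5-dihydroxyphenyl)-2-(methylsulfonyl)acetate F3.
- Hot HCl–AcOH as in step 2 takes F3 through 2-(3-bromo-4,5-dihydroxyphenyl)-2-(methylsulfonyl)acetic acid F4 to 3-bromo-5-[(methylsulfonyl)methyl]benzene-1,2-diol F5.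
- One equivalent of Br2 in AcOH then brominates para to the hydroxyl, between the bromine and the side chain. This is the same outcome as the known conversion of 3-bromo-4,5-dihydroxybenzaldehyde into its 2,3-dibromo derivative. The route is rejoined at compound 8.

Step 2 is the least risky, but hot mineral acid may be slow on the hindered ester or may degrade the catechol. The fallback sets out from compound 1 and uses an ester that leaves by acid-catalysed elimination instead of hydrolysis.
- tert-Butyl bromoacetate (CC(C)(C)OC(=O)CBr) and sodium methanesulfinate (CS(=O)[O-].[Na+]) in DMF give tert-butyl 2-(methylsulfonyl)acetate F6.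
- F6 is coupled with catechol 1 under the step 1 conditions (via 3) to give tert-butyl 2-(3,4-dihydroxyphenyl)-2-(methylsulfonyl)acetate F7.
- Catalytic TsOH in toluene at 90 °C expels 2-methylpropene to give acid 5, which decarboxylates in the same flask, and the route is rejoined at compound 6.

**Further compounds**
F1 | step 1 | methyl 2-(3,4-dimethoxyphenyl)-2-(methylsulfonyl)acetate, racemic | COC(=O)C(c1ccc(OC)c(OC)c1)S(C)(=O)=O
F2 | step 3 | 3-bromo-o-benzoquinone (3-bromocyclohexa-3,5-diene-1,2-dione) | O=C1C=CC=C(Br)C1=O
F3 | step 3 | methyl 2-(3-bromo-4,5-dihydroxyphenyl)-2-(methylsulfonyl)acetate, racemic | COC(=O)C(c1cc(O)c(O)c(Br)c1)S(C)(=O)=O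
F4 | step 3 | 2-(3-bromo-4,5-dihydroxyphenyl)-2-(methylsulfonyl)acetic acid, racemic | OC(=O)C(c1cc(O)c(O)c(Br)c1)S(C)(=O)=O
F5 | step 3 | 3-bromo-5-[(methylsulfonyl)methyl]benzene-1,2-diol | CS(=O)(=O)Cc1cc(O)c(O)c(Br)c1
F6 | step 2 | tert-butyl 2-(methylsulfonyl)acetate | CC(C)(C)OC(=O)CS(C)(=O)=O
F7 | step 2 | tert-butyl 2-(3,4-dihydroxyphenyl)-2-(methylsulfonyl)acetate, racemic | CC(C)(C)OC(=O)C(c1ccc(O)c(O)c1)S(C)(=O)=O
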